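**Plan**

1. Last cuts: the methyl ester and the epoxide oxygen (the epoxide is made from the (E)-alkene at the end). Next cut: the C(sp3)–C(sp2) bond between the second CH2 of the dioxane side arm and the alkene CH (B-alkyl Suzuki coupling), giving vinyl iodide 13 and 6-vinyl-1,2-dioxane 26.
2. Cyclohexene ring: the unit C(CH3)=C(chain)–C(CH3)2 is a masked 2-alkyl-3-methylcyclohex-2-enone. The ring C–CH3 comes from an enol triflate and one CH3 of C(CH3)2 from conjugate addition. The enone is cut at its C=C (chain-bearing carbon to the later C(CH3)2 carbon, aldol) and at the CH2–CH2 bond next to that carbon (Michael): a Robinson annulation of vinyl ketone 4 with ethyl acetoacetate.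
3. Dioxane ring: both C–O bonds form with inversion. H2O2 opens an (R)-2,2-disubstituted epoxide at its tertiary carbon, then the hydroperoxide displaces a secondary mesylate (6-exo-tet).
4. Forward order: cyclohexene ring (steps 3–5), (E)-vinyl iodide (6); right-fragment chain (7–11), dioxane ring (12–13), ester and vinyl handle (14–17); fragment union (18); epoxide (19); acid (20).
5. Stereochemistry: the quaternary peroxide carbon comes from (S)-2-methylglycidol (one inversion). The ring CH and the α-methyl carbon come from a tartrate-controlled anti crotylboration (CH inverted on ring closure). Alkene geometry comes from syn-carboalumination, and the epoxide carbons from the L-fructose-derived dioxirane catalyst.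

Key step: step 3

Remark: (S)-2-methylglycidol, the (R,R)-tartrate (E)-crotylboronate and the L-fructose-derived ketone catalyst are taken as purchasable or made by their standard preparations; the terminal alkyne of 4–11 may be metalated by the organometallic reagents of steps 2, 4 and 5 (hence the excess) and is restored on work-up.

**Step 1**
Reactants: 1 hex-5-ynoic acid
Product: 3 N-methoxy-N-methylhex-5-ynamide, via acyl imidazole 2 (not isolated)
Conditions: CDI, CH2Cl2, rt; then MeNH(OMe)·HCl, rt
Reagents that add atoms: N,O-dimethylhydroxylamine hydrochloride (CNOC.Cl)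
Why: Weinreb amide formation through the acyl imidazole gives an acyl donor that stops organometallic addition at the ketone stage.

**Step 2**
Reactants: 3 N-methoxy-N-methylhex-5-ynamide
Product: 4 oct-1-en-7-yn-3-one
Conditions: CH2=CHMgBr (2.5 equiv), THF, −20 → 0 °C; inverse quench into cold 1 M HCl
Reagents that add atoms: vinylmagnesium bromide (C=C[Mg]Br)
Why: Grignard addition to a Weinreb amide gives a stable magnesium chelate that collapses to the vinyl ketone only on acidic quench, so over-addition and conjugate addition of the liberated amine should be avoided.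

**Step 3**
Reactants: 4 oct-1-en-7-yn-3-one; 5 ethyl acetoacetate
Product: 8 2-(but-3-yn-1-yl)-3-methylcyclohex-2-en-1-one, via Michael adduct 6 (not isolated), via cyclohexenone ester 7 (not isolated)
Conditions: NaOEt (0.2 equiv), EtOH, 0 °C → rt, then reflux; aq KOH, reflux; HCl to pH 2, 50 °C
Reagents that add atoms: none
Why: Robinson annulation: ethoxide forms the stabilised carbanion of 5, which adds in a Michael sense to the unsubstituted β-carbon of 4 and so makes the CH2–CH2 bond that lies next to the future quaternary carbon (6). The chain ketone then enolises toward the CH2 that carries the butynyl arm and this enolate attacks the acetyl carbonyl in a 6-(enolendo)-exo-trig aldol closure; E1cB loss of water gives the tetrasubstituted enone C=C (7), which is the bond between the chain-bearing ring carbon and the carbon that later becomes C(CH3)2. Hot aqueous KOH saponifies the ester, which is vinylogously β to the ketone, and acidification releases CO2; this is the classical alkyl vinyl ketone/acetoacetate route to 2-alkyl-3-methylcyclohexenones. No stereocentre survives, because the ester-bearing carbon ends as CH2. The selectivity needed is the direction of the aldol (chain CH2 onto the acetyl C=O, not acetyl CH3 onto the chain ketone); aldol additions are reversible here and dehydration drains only the more substituted conjugated enone, as in the cyclisation of 2,6-diketones. The terminal alkyne is inert to alkoxide and hydroxide at these temperatures.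

**Step 4**
Reactants: 8 2-(but-3-yn-1-yl)-3-methylcyclohex-2-en-1-one
Product: 10 2-(but-3-yn-1-yl)-3,3-dimethylcyclohex-1-en-1-yl trifluoromethanesulfonate, via lithium enolate 9 (not isolated)
Conditions: Me2CuLi (from MeLi and CuI, 2.5 equiv), Et2O, −20 → 0 °C; then PhNTf2, THF, 0 °C → rt
Reagents that add atoms: lithium dimethylcuprate ([Li+].C[Cu-]C); N-phenylbis(trifluoromethanesulfonimide) (O=S(=O)(N(c1ccccc1)S(=O)(=O)C(F)(F)F)C(F)(F)F)
Why: Cuprate 1,4-addition to the β,β-disubstituted enone makes the quaternary C(CH3)2 carbon and releases the enolate regiospecifically toward the chain-bearing carbon, so O-triflation fixes the tetrasubstituted C=C where the target needs it (conjugate addition–enolate trapping).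

**Step 5**
Reactants: 10 2-(but-3-yn-1-yl)-3,3-dimethylcyclohex-1-en-1-yl trifluoromethanesulfonate
Product: 11 2-(but-3-yn-1-yl)-1,3,3-trimethylcyclohex-1-ene
Conditions: Me2CuLi (from MeLi and CuI, 3 equiv), THF, −15 → 0 °C
Reagents that add atoms: lithium dimethylcuprate ([Li+].C[Cu-]C)
Why: Cuprate cross-coupling of an enol triflate replaces OTf by methyl without moving the double bond, and a metalated alkynyl group acts only as a non-transferable ligand.

**Step 6**
Reactants: 11 2-(but-3-yn-1-yl)-1,3,3-trimethylcyclohex-1-ene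
Product: 13 2-[(3E)-4-iodo-3-methylbut-3-en-1-yl]-1,3,3-trimethylcyclohex-1-ene, via vinylalane 12 (not isolated)
Conditions: AlMe3 (3 equiv), Cp2ZrCl2 (0.25 equiv), CH2Cl2, 0 °C → rt; then I2, THF, −30 → 0 °C
Reagents that add atoms: trimethylaluminium (C[Al](C)C); iodine (II)
Why: Negishi carboalumination adds CH3 and Al syn across the terminal alkyne with CH3 on the internal carbon, and iodinolysis with retention gives the (E)-trisubstituted vinyl iodide; the hindered ring alkene is inert.

**Step 7**
Reactants: 14 (S)-2-methylglycidol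
Product: 15 (2R)-2-methylhex-5-ene-1,2-diol
Conditions: CH2=CHCH2MgCl (2.5 equiv), CuI (5 mol %), THF, −40 → 0 °C; aq NH4Cl
Reagents that add atoms: allylmagnesium chloride (C=CC[Mg]Cl)
Why: Copper-catalysed Grignard opening of the 2,2-disubstituted epoxide occurs at its CH2 terminus (SN2), so the tertiary stereocentre of 14 is carried over untouched.

**Step 8**
Reactants: 15 (2R)-2-methylhex-5-ene-1,2-diol
Product: 16 (2R)-2-(but-3-en-1-yl)-2-methyloxirane
Conditions: NaH (2.2 equiv), 1-(p-toluenesulfonyl)imidazole, THF, 0 °C → rt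
Reagents that add atoms: none
Why: Selective sulfonylation of the primary alkoxide and 3-exo-tet displacement by the tertiary alkoxide (Williamson-type closure) re-form the epoxide on the other arm without breaking a bond at the stereocentre.

**Step 9**
Reactants: 16 (2R)-2-(but-3-en-1-yl)-2-methyloxirane
Product: 17 3-[(2R)-2-methyloxiran-2-yl]propanal
Conditions: O3, CH2Cl2, −78 °C; then Me2S, −78 °C → rt
Reagents that add atoms: ozone ([O-][O+]=O)
Why: Ozonolysis with reductive work-up cleaves the only alkene to the aldehyde and leaves the epoxide alone.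

**Step 10**
Reactants: 17 3-[(2R)-2-methyloxiran-2-yl]propanal
Product: 18 (3S,4R)-3-methyl-6-[(2R)-2-methyloxiran-2-yl]hex-1-en-4-ol
Conditions: (R,R)-diisopropyl tartrate (E)-crotylboronate, 4 Å molecular sieves, toluene, −78 °C; aq NaHCO3
Reagents that add atoms: diisopropyl (4R,5R)-2-[(2E)-but-2-en-1-yl]-1,3,2-dioxaborolane-4,5-dicarboxylate (C/C=C/CB1O[C@H]([C@@H](O1)C(=O)OC(C)C)C(=O)OC(C)C)
Why: Roush crotylboration through a closed chair transition state: the (E)-crotyl geometry sets OH and CH3 anti and the (R,R)-tartrate directs attack to the Si face of the aldehyde (reagent control), under Lewis-acid-free conditions that spare the epoxide.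

**Step 11**
Reactants: 18 (3S,4R)-3-methyl-6-[(2R)-2-methyloxiran-2-yl]hex-1-en-4-ol
Product: 19 (3S,4R)-3-methyl-6-[(2R)-2-methyloxiran-2-yl]hex-1-en-4-yl methanesulfonate
Conditions: MsCl, Et3N, CH2Cl2, 0 °C
Reagents that add atoms: methanesulfonyl chloride (CS(=O)(=O)Cl)
Why: Sulfonylation converts the secondary alcohol into a leaving group with retention at carbon.

**Step 12**
Reactants: 19 (3S,4R)-3-methyl-6-[(2R)-2-methyloxiran-2-yl]hex-1-en-4-yl methanesulfonate
Product: 20 (2S,5R,6S)-2-hydroperoxy-1-hydroxy-2,6-dimethyloct-7-en-5-yl methanesulfonate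
Conditions: anhydrous H2O2 in Et2O, H3PMo12O40 (5 mol %), rt
Reagents that add atoms: hydrogen peroxide (OO)
Why: Acid-catalysed perhydrolysis of the epoxide should take place at the tertiary carbon with inversion (borderline SN2 opening of the activated epoxide), giving the tertiary hydroperoxide while mesylate and monosubstituted alkene stay inert.

**Step 13**
Reactants: 20 (2S,5R,6S)-2-hydroperoxy-1-hydroxy-2,6-dimethyloct-7-en-5-yl methanesulfonate
Product: 21 [(3S,6S)-6-[(2S)-but-3-en-2-yl]-3-methyl-1,2-dioxan-3-yl]methanol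
Conditions: CsOH·H2O (1.1 equiv), DMF, 0 °C → rt
Reagents that add atoms: none
Why: Intramolecular alkylation of the hydroperoxide (the most acidic OH and an α-effect nucleophile) by 6-exo-tet SN2 displacement of the secondary mesylate closes the 1,2-dioxane with inversion at the ring CH carbon.

**Step 14**
Reactants: 21 [(3S,6S)-6-[(2S)-but-3-en-2-yl]-3-methyl-1,2-dioxan-3-yl]methanol
Product: 23 (2R)-2-[(3S,6S)-6-(hydroxymethyl)-6-methyl-1,2-dioxan-3-yl]propanoic acid, via aldehyde 22 (not isolated)
Conditions: O3, CH2Cl2, −78 °C; Me2S; then NaClO2, NaH2PO4, 2-methylbut-2-ene, t-BuOH/H2O, 0 °C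
Reagents that add atoms: ozone ([O-][O+]=O); sodium chlorite ([Na+].[O-]Cl=O)
Why: Ozonolysis of the remaining vinyl group and buffered Pinnick oxidation of the crude aldehyde unmask the carboxylic acid without epimerising the α-carbon or touching the dialkyl peroxide and the primary alcohol.

**Step 15**
Reactants: 23 (2R)-2-[(3S,6S)-6-(hydroxymethyl)-6-methyl-1,2-dioxan-3-yl]propanoic acid
Product: 24 methyl (2R)-2-[(3S,6S)-6-(hydroxymethyl)-6-methyl-1,2-dioxan-3-yl]propanoate
Conditions: Me3SiCHN2, MeOH/toluene, 0 °C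
Reagents that add atoms: (trimethylsilyl)diazomethane (C[Si](C)(C)C=[N+]=[N-])
Why: Esterification with (trimethylsilyl)diazomethane is selective for the carboxylic acid and needs neither acid nor base.

**Step 16**
Reactants: 24 methyl (2R)-2-[(3S,6S)-6-(hydroxymethyl)-6-methyl-1,2-dioxan-3-yl]propanoate
Product: 25 methyl (2R)-2-[(3S,6S)-6-formyl-6-methyl-1,2-dioxan-3-yl]propanoate
Conditions: Dess–Martin periodinane, CH2Cl2, 0 °C → rt
Reagents that add atoms: none
Why: Dess–Martin oxidation of the neopentyl-type primary alcohol under neutral conditions gives an aldehyde that has no α-hydrogen.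

**Step 17**
Reactants: 25 methyl (2R)-2-[(3S,6S)-6-formyl-6-methyl-1,2-dioxan-3-yl]propanoate
Product: 26 methyl (2R)-2-[(3S,6S)-6-ethenyl-6-methyl-1,2-dioxan-3-yl]propanoate
Conditions: Ph3PCH3Br, KN(SiMe3)2, THF, −78 → 0 °C
Reagents that add atoms: methyltriphenylphosphonium bromide (C[P+](c1ccccc1)(c1ccccc1)c1ccccc1.[Br-])
Why: Wittig methylenation of the non-enolisable aldehyde at low temperature should leave the ester and the dialkyl peroxide untouched.

**Step 18**
Reactants: 26 methyl (2R)-2-[(3S,6S)-6-ethenyl-6-methyl-1,2-dioxan-3-yl]propanoate; 13 2-[(3E)-4-iodo-3-methylbut-3-en-1-yl]-1,3,3-trimethylcyclohex-1-ene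
Product: 28 methyl (2R)-2-[(3S,6R)-6-methyl-6-[(3E)-4-methyl-6-(2,6,6-trimethylcyclohex-1-en-1-yl)hex-3-en-1-yl]-1,2-dioxan-3-yl]propanoate, via alkylborane 27 (not isolated)
Conditions: 9-BBN-H, THF, rt; then 13, Pd(dppf)Cl2 (5 mol %), AsPh3, Cs2CO3, DMF/THF/H2O, rt
Reagents that add atoms: none
Why: Anti-Markovnikov hydroboration of the only alkene of 26 and B-alkyl Suzuki–Miyaura coupling with the vinyl iodide join the fragments with retention of the (E) geometry, a reaction type that should tolerate esters and dialkyl peroxides.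

**Step 19**
Reactants: 28 methyl (2R)-2-[(3S,6R)-6-methyl-6-[(3E)-4-methyl-6-(2,6,6-trimethylcyclohex-1-en-1-yl)hex-3-en-1-yl]-1,2-dioxan-3-yl]propanoate
Product: 29 methyl (2R)-2-[(3S,6R)-6-methyl-6-[2-[(2S,3S)-3-methyl-3-[2-(2,6,6-trimethylcyclohex-1-en-1-yl)ethyl]oxiran-2-yl]ethyl]-1,2-dioxan-3-yl]propanoate
Conditions: 1,2:4,5-di-O-isopropylidene-β-L-erythro-2,3-hexodiulo-2,6-pyranose (30 mol %), KHSO5 (as 2KHSO5·KHSO4·K2SO4), K2CO3, Bu4NHSO4, MeCN/dimethoxymethane/aqueous buffer (pH 10.5), 0 °C
Reagents that add atoms: potassium peroxymonosulfate ([K+].[O-]S(=O)(=O)OO)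
Why: Shi epoxidation: the chiral dioxirane from the L-fructose-derived ketone transfers oxygen through a spiro transition state to one face of the (E)-trisubstituted alkene (reagent control, giving the (S,S)-epoxide), and its bulk should disfavour the tetrasubstituted ring alkene flanked by the quaternary carbon.

**Step 20**
Reactants: 29 methyl (2R)-2-[(3S,6R)-6-methyl-6-[2-[(2S,3S)-3-methyl-3-[2-(2,6,6-trimethylcyclohex-1-en-1-yl)ethyl]oxiran-2-yl]ethyl]-1,2-dioxan-3-yl]propanoate
Product: 30 (2R)-2-[(3S,6R)-6-methyl-6-[2-[(2S,3S)-3-methyl-3-[2-(2,6,6-trimethylcyclohex-1-en-1-yl)ethyl]oxiran-2-yl]ethyl]-1,2-dioxan-3-yl]propanoic acid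
Conditions: LiOH, THF/H2O, 0 °C → rt; then 0.5 M HCl to pH 4 at 0 °C
Reagents that add atoms: lithium hydroxide ([Li+].[OH-])
Why: Saponification of the methyl ester at low temperature is a standard last step for 1,2-dioxane esters of this kind, and epoxide and peroxide should survive hydroxide and brief mild acidification.

**Compound list**

1 | hex-5-ynoic acid | C#CCCCC(=O)O | starting material
2 | 1-(hex-5-ynoyl)-1H-imidazole | C#CCCCC(=O)n1ccnc1 | intermediate
3 | N-methoxy-N-methylhex-5-ynamide | C#CCCCC(=O)N(C)OC | intermediate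
4 | oct-1-en-7-yn-3-one | C=CC(=O)CCCC#C | intermediate
5 | ethyl acetoacetate | CCOC(=O)CC(C)=O | starting material
6 | ethyl 2-acetyl-5-oxodec-9-ynoate | CCOC(=O)C(C(C)=O)CCC(=O)CCCC#C | intermediate
7 | ethyl 3-(but-3-yn-1-yl)-2-methyl-4-oxocyclohex-2-ene-1-carboxylate | CCOC(=O)C1CCC(=O)C(CCC#C)=C1C | intermediate
8 | 2-(but-3-yn-1-yl)-3-methylcyclohex-2-en-1-one | CC1=C(CCC#C)C(=O)CCC1 | intermediate
9 | lithium 2-(but-3-yn-1-yl)-3,3-dimethylcyclohex-1-en-1-olate | [Li+].[O-]C1=C(CCC#C)C(C)(C)CCC1 | intermediate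
10 | 2-(but-3-yn-1-yl)-3,3-dimethylcyclohex-1-en-1-yl trifluoromethanesulfonate | C#CCCC1=C(OS(=O)(=O)C(F)(F)F)CCCC1(C)C | intermediate
11 | 2-(but-3-yn-1-yl)-1,3,3-trimethylcyclohex-1-ene | CC1=C(CCC#C)C(C)(C)CCC1 | intermediate
12 | dimethyl[(1E)-2-methyl-4-(2,6,6-trimethylcyclohex-1-en-1-yl)but-1-en-1-yl]alumane | CC1=C(CC/C(C)=C/[Al](C)C)C(C)(C)CCC1 | intermediate
13 | 2-[(3E)-4-iodo-3-methylbut-3-en-1-yl]-1,3,3-trimethylcyclohex-1-ene | CC1=C(CC/C(C)=C/I)C(C)(C)CCC1 | intermediate
14 | (S)-2-methylglycidol, [(2S)-2-methyloxiran-2-yl]methanol | OC[C@@]1(C)CO1 | starting material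
15 | (2R)-2-methylhex-5-ene-1,2-diol | OC[C@@](O)(C)CCC=C | intermediate
16 | (2R)-2-(but-3-en-1-yl)-2-methyloxirane | C1[C@@](O1)(C)CCC=C | intermediate
17 | 3-[(2R)-2-methyloxiran-2-yl]propanal | C1[C@@](O1)(C)CCC=O | intermediate
18 | (3S,4R)-3-methyl-6-[(2R)-2-methyloxiran-2-yl]hex-1-en-4-ol | C1[C@@](O1)(C)CC[C@@H](O)[C@@H](C)C=C | intermediate
19 | (3S,4R)-3-methyl-6-[(2R)-2-methyloxiran-2-yl]hex-1-en-4-yl methanesulfonate | C1[C@@](O1)(C)CC[C@@H](OS(C)(=O)=O)[C@@H](C)C=C | intermediate
20 | (2S,5R,6S)-2-hydroperoxy-1-hydroxy-2,6-dimethyloct-7-en-5-yl methanesulfonate | OC[C@](OO)(C)CC[C@@H](OS(C)(=O)=O)[C@@H](C)C=C | intermediate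
21 | [(3S,6S)-6-[(2S)-but-3-en-2-yl]-3-methyl-1,2-dioxan-3-yl]methanol | OC[C@]1(C)CC[C@@H]([C@@H](C)C=C)OO1 | intermediate
22 | (2R)-2-[(3S,6S)-6-(hydroxymethyl)-6-methyl-1,2-dioxan-3-yl]propanal | OC[C@]1(C)CC[C@@H]([C@@H](C)C=O)OO1 | intermediate
23 | (2R)-2-[(3S,6S)-6-(hydroxymethyl)-6-methyl-1,2-dioxan-3-yl]propanoic acid | OC[C@]1(C)CC[C@@H]([C@@H](C)C(=O)O)OO1 | intermediate
24 | methyl (2R)-2-[(3S,6S)-6-(hydroxymethyl)-6-methyl-1,2-dioxan-3-yl]propanoate | OC[C@]1(C)CC[C@@H]([C@@H](C)C(=O)OC)OO1 | intermediate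
25 | methyl (2R)-2-[(3S,6S)-6-formyl-6-methyl-1,2-dioxan-3-yl]propanoate | O=C[C@]1(C)CC[C@@H]([C@@H](C)C(=O)OC)OO1 | intermediate
26 | methyl (2R)-2-[(3S,6S)-6-ethenyl-6-methyl-1,2-dioxan-3-yl]propanoate | C=C[C@]1(C)CC[C@@H]([C@@H](C)C(=O)OC)OO1 | intermediate
27 | methyl (2R)-2-[(3S,6R)-6-[2-(9-borabicyclo[3.3.1]nonan-9-yl)ethyl]-6-methyl-1,2-dioxan-3-yl]propanoate | C1CC2CCCC(C1)B2CC[C@]1(C)CC[C@@H]([C@@H](C)C(=O)OC)OO1 | intermediate
28 | methyl (2R)-2-[(3S,6R)-6-methyl-6-[(3E)-4-methyl-6-(2,6,6-trimethylcyclohex-1-en-1-yl)hex-3-en-1-yl]-1,2-dioxan-3-yl]propanoate | CC1=C(CC/C(C)=C/CC[C@]2(C)CC[C@@H]([C@@H](C)C(=O)OC)OO2)C(C)(C)CCC1 | intermediate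
29 | methyl (2R)-2-[(3S,6R)-6-methyl-6-[2-[(2S,3S)-3-methyl-3-[2-(2,6,6-trimethylcyclohex-1-en-1-yl)ethyl]oxiran-2-yl]ethyl]-1,2-dioxan-3-yl]propanoate | CC1=C(CC[C@]2(C)O[C@H]2CC[C@]2(C)CC[C@@H]([C@@H](C)C(=O)OC)OO2)C(C)(C)CCC1 | intermediate
30 | (2R)-2-[(3S,6R)-6-methyl-6-[2-[(2S,3S)-3-methyl-3-[2-(2,6,6-trimethylcyclohex-1-en-1-yl)ethyl]oxiran-2-yl]ethyl]-1,2-dioxan-3-yl]propanoic acid | CC1=C(CC[C@]2(C)O[C@H]2CC[C@]2(C)CC[C@@H]([C@@H](C)C(=O)O)OO2)C(C)(C)CCC1 | target

**Step count and risks**

Total steps: 20. Longest linear sequence: 14 steps (steps 7–20, from 14).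

Steps most likely to fail:

1. Step 19. The risk is loss of site selectivity: the electron-rich tetrasubstituted ring alkene may be oxidised by the dioxirane in competition with the chain alkene. Fallback (sets out from 10 and 26, returns at 29): the ring alkene is kept masked as its electron-poor enol triflate until after the epoxidation. Carboalumination–iodination of 10 (AlMe3, Cp2ZrCl2; then I2) should give the iodo enol triflate F1. Hydroboration of 26 with 9-BBN-H to 27 and Suzuki–Miyaura coupling with F1 at its C–I bond (Pd(dppf)Cl2, AsPh3, Cs2CO3) should give the coupled enol triflate F2. Epoxidation under the conditions of step 19, to which the enol triflate is inert, should give the epoxy enol triflate F3. Negishi methylation (MeZnCl, Pd(dppf)Cl2, THF, rt) then rejoins the route at 29.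

2. Step 18. The risk is reductive cleavage of the O–O bond by zerovalent palladium or the borane, or slow hydroboration of the vinyl group on the quaternary carbon followed by protodeboronation. Fallback (sets out from 11 and 25, returns at 28): the fragments are joined by olefination and the new alkene is then saturated. Carboalumination of 11 (AlMe3, Cp2ZrCl2) quenched with paraformaldehyde should give the allylic alcohol F4. Ph3P·HBr in MeOH should convert it into the allylic phosphonium bromide F5. Wittig olefination of aldehyde 25 with F5 and KN(SiMe3)2 (THF, −78 °C) should give the diene ester F6. Diimide (potassium azodicarboxylate, AcOH, MeOH) should reduce only the 1,2-disubstituted C=C and give 28.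

3. Step 13. The risk is base-induced elimination of the mesylate toward the allylic hydrogen, or O-alkylation by the primary alkoxide (oxane formation), outcompeting peroxide ring closure. Fallback (sets out from 19, returns at 21): the order of the two C–O bond formations is reversed. Displacement of the mesylate of 19 by hydroperoxide (50% H2O2, KOH, MeOH, 0 °C → rt; SN2 with inversion) should give the hydroperoxy epoxide F7. Catalytic camphorsulfonic acid in CH2Cl2 should then open the epoxide at its tertiary carbon by the internal hydroperoxide (6-exo, inversion) and give 21.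

**Further compounds**

F1 | step 19 | 2-[(3E)-4-iodo-3-methylbut-3-en-1-yl]-3,3-dimethylcyclohex-1-en-1-yl trifluoromethanesulfonate | I/C=C(C)/CCC1=C(OS(=O)(=O)C(F)(F)F)CCCC1(C)C
F2 | step 19 | methyl (2R)-2-[(3S,6R)-6-[(3E)-6-[6,6-dimethyl-2-(trifluoromethanesulfonyloxy)cyclohex-1-en-1-yl]-4-methylhex-3-en-1-yl]-6-methyl-1,2-dioxan-3-yl]propanoate | FC(F)(F)S(=O)(=O)OC1=C(CC/C(C)=C/CC[C@]2(C)CC[C@@H]([C@@H](C)C(=O)OC)OO2)C(C)(C)CCC1
F3 | step 19 | methyl (2R)-2-[(3S,6R)-6-[2-[(2S,3S)-3-[2-[6,6-dimethyl-2-(trifluoromethanesulfonyloxy)cyclohex-1-en-1-yl]ethyl]-3-methyloxiran-2-yl]ethyl]-6-methyl-1,2-dioxan-3-yl]propanoate | FC(F)(F)S(=O)(=O)OC1=C(CC[C@]2(C)O[C@H]2CC[C@]2(C)CC[C@@H]([C@@H](C)C(=O)OC)OO2)C(C)(C)CCC1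
F4 | step 18 | (2E)-3-methyl-5-(2,6,6-trimethylcyclohex-1-en-1-yl)pent-2-en-1-ol | CC1=C(CC/C(C)=C/CO)C(C)(C)CCC1
F5 | step 18 | [(2E)-3-methyl-5-(2,6,6-trimethylcyclohex-1-en-1-yl)pent-2-en-1-yl]triphenylphosphonium bromide | CC1=C(CC/C(C)=C/C[P+](c2ccccc2)(c2ccccc2)c2ccccc2)C(C)(C)CCC1.[Br-]
F6 | step 18 | methyl (2R)-2-[(3S,6S)-6-methyl-6-[(3E)-4-methyl-6-(2,6,6-trimethylcyclohex-1-en-1-yl)hexa-1,3-dien-1-yl]-1,2-dioxan-3-yl]propanoate (mixture at the 1,2-double bond) | CC1=C(CC/C(C)=C/C=C[C@]2(C)CC[C@@H]([C@@H](C)C(=O)OC)OO2)C(C)(C)CCC1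
F7 | step 13 | (2R)-2-[(3S,4S)-3-hydroperoxy-4-methylhex-5-en-1-yl]-2-methyloxirane | C1[C@@](O1)(C)CC[C@H](OO)[C@@H](C)C=C
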